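All constants come from no measurement; the rest is arithmetic.

Start from the closed flask, south, and set the dosed flask, west, beside it: your hunch that dosing the second substrate pays can be reckoned before either is run.

common to all: starting material 0.10 M; enzyme 17 µM; impurity 2.6 µM

| charge | second substrate | remark | time |
|---|---|---|---|
| north | 0.0500 M | a single well-mixed tank run continuously and read at steady state, 6.0 min in it on average |  |
| west | 0.0500 M (fed, over 6.00 min) | all but second substrate at the start; second substrate goes in evenly over 6.00 min, the run ends at 6.0 min | 6.0 min |
| north-east | 0.0500 M | a tube with plug flow, the mixed feed as stated, residence time 6.0 min | 6.0 min |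
| south | 0.0500 M | everything together in a closed stirred flask, run for 6.0 min | 6.0 min |

    starting material + enzyme ⇌ complex A (K1 = 2.2 M⁻¹, k1 = 10000 M⁻¹ s⁻¹)
    complex A → enzyme + target (k2 = 130 s⁻¹)
    second substrate + enzyme ⇌ complex B (K3 = 20 M⁻¹, k3 = 3900 M⁻¹ s⁻¹)
    complex B → enzyme + second product (k4 = 14 s⁻¹)
    starting material → uncatalysed product (k5 = 0.0015 s⁻¹)
    enzyme + impurity → spent catalyst (k6 = 2.0 × 10⁵ M⁻¹ s⁻¹)

* the set-up with the highest amount of target at the outlet or at the end, in percent of the starting material put in ("none" if the first two lie within 2 percentage points) (north / west / north-east / south / none)
* amount of target at the outlet or at the end, in percent of the starting material put in, north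
* amount of target at the outlet or at the end, in percent of the starting material put in, west
* amount of target at the outlet or at the end, in percent of the starting material put in, north-east
* amount of target at the outlet or at the end, in percent of the starting material put in, south

Take the enzyme first. The impurity meets it within about 0.294 s, far shorter than the run, and there is less impurity than enzyme, so count 14.4 µM of working enzyme. Write the Michaelis constants from the rate constants: 0.468 M for starting material, 0.0536 M for second substrate. Now multiply the turnover of complex A, 130 s⁻¹, by the working enzyme and divide by its Michaelis constant. Call this pseudo-first-order constant the enzyme pace: 0.240 min⁻¹. The same sum for second substrate gives 0.226 min⁻¹.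

Let D be one plus each concentration over its Michaelis constant. Enzyme takes starting material at the pace over D, and the uncatalysed step takes it at 0.09 min⁻¹. So the split, the share going to target, is the pace over the pace plus 0.09 min⁻¹ times D.

Solve both ends and join them. South starts at D = 2.15 and ends near 1.56, so take the mean, 1.85. That gives 43.2% target, and the plug-flow tube, north-east, is the same flask in motion. West starts at 1.21 and ends near 1.72, which joins to 1.47 and gives 50.5%. The tank, north, sits at its outlet state, D near 1.63, which gives 36.5%. I would commit to west.

The forecast also names west, on the grounds “Fed-batch keeps competitor low”: 37% north, 51.6% west, 43.9% north-east, 43.9% south. My west lies 1.1 percentage points below it.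

The simulation gives west: 37.0% north, 51.7% west, 44.0% north-east, 44.0% south.

In west, the step from complex A to target had 72% of its turnover behind it by 3.00 min, while complex B rose from 21.3% of the catalyst then to 31.5% at 6.00 min. West ended with 51.7% target and 26.9% uncatalysed product, a split of 65.8%; joining D from its simulated end gives 65.0%. In the neighbour of west charged with 1.0 × 10⁻⁵ M enzyme, the pace is about half of west's, 0.123 min⁻¹, and the same join gives 47.4%. That flask ended with 31.2% target and 33.1% uncatalysed product, a split of 48.5%.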